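## Retrosynthetic overview

1. Target ⇒ selective aryl-acetate methanolysis and autoxidation of a tetraacetoxyarene ⇒ Thiele–Winter acetoxylation of a 2-alkyl-6-methoxy-1,4-benzoquinone (ring hydroxylation and O-acetylation come last).
2. Methoxyquinone ⇒ oxidative ipso-decarboxylation of a 4-hydroxy-2-methoxy-6-alkylbenzoic acid (the O-methylated alkylresorcylic acid).
3. Benzene ring (the only ring, formed once) ⇒ polyketide-type C-2→C-7 aldol closure and aromatisation of a tetraketide, released in the flask from a 6-(2-oxoalkyl)-4-methoxy-2-pyrone.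
4. Tetraketide pyrone ⇒ Claisen union of lithiated 4-methoxy-6-methyl-2-pyrone (triketide lactone methyl ether) with methyl (R)-3-hydroxyhexadecanoate, the starter unit that carries the stereocentre.
5. (R)-Hydroxy ester ⇒ Noyori hydrogenation of the β-keto ester made from tetradecanoyl chloride and Meldrum's acid.

Assumption: the biosynthesis is taken to be the alkylresorcinol pathway (as for sorgoleone and maesanin): an (R)-3-hydroxypalmitoyl starter plus three malonates, C-2→C-7 aldol closure with loss of the carboxyl carbon, then O-methylation, ring hydroxylation/oxidation and O-acetylation; the target stereocentre is (R).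

## Route

Step 1
Reactants: 1 tetradecanoyl chloride; 2 Meldrum's acid (2,2-dimethyl-1,3-dioxane-4,6-dione)
Product: 4 methyl 3-oxohexadecanoate, via acyl Meldrum's acid 3 (not isolated)
Conditions: pyridine (2 equiv), CH2Cl2, 0 °C → rt; then MeOH, reflux
Reagents that add atoms: methanol, CO
Why: C-acylation of Meldrum's acid followed by methanolysis with loss of acetone and CO2 (Oikawa–Yonemitsu β-keto ester synthesis) is a standard one-acetate extension of a fatty acyl chloride; no stereocentre is formed.

Step 2
Reactants: 4 methyl 3-oxohexadecanoate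
Product: 5 methyl (3R)-3-hydroxyhexadecanoate
Conditions: H2 (50 atm), RuCl2[(R)-BINAP] (0.2 mol %), MeOH, 50 °C
Reagents that add atoms: none
Why: Noyori asymmetric hydrogenation of a β-keto ester, in which the ester-chelated ketone is reduced on the face set by (R)-BINAP to give the (3R)-alcohol (same sense as for methyl acetoacetate and methyl 3-oxotetradecanoate, ≥97% ee expected); this sets the only stereocentre of the target.

Step 3
Reactants: 5 methyl (3R)-3-hydroxyhexadecanoate; 6 4-methoxy-6-methyl-2H-pyran-2-one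
Product: 7 6-[(4R)-4-hydroxy-2-oxoheptadecyl]-4-methoxy-2H-pyran-2-one
Conditions: 6 (3.2 equiv), LiN(i-Pr)2 (3.2 equiv), THF, −78 °C; then 5, −78 → −20 °C; AcOH
Reagents that add atoms: none
Why: crossed Claisen condensation in which the vinylogous lithium enolate at the 6-methyl group of 6 is acylated by the ester of 5 (one equivalent is spent on the hydroxyl and one on the acidic product methylene, as in enolate condensations with free β-hydroxy esters), the lithium alkoxide being a non-leaving group so that C-3 neither eliminates nor epimerises.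

Step 4
Reactants: 7 6-[(4R)-4-hydroxy-2-oxoheptadecyl]-4-methoxy-2H-pyran-2-one
Product: 10 2-[(2R)-2-hydroxypentadecyl]-6-methoxy-1,4-benzoquinone, via ring-opened enoic acid 8 (not isolated), via methoxy hydroxybenzoic acid 9 (not isolated)
Conditions: 2 M aq KOH, 1,4-dioxane, Ar, rt → 45 °C; AcOH to pH 6.5–7; then ON(SO3K)2 (2.5 equiv), H2O/acetone, 0 °C → rt
Reagents that add atoms: potassium nitrosodisulfonate (Fremy's salt), [O]N(S(=O)(=O)[O-])S(=O)(=O)[O-].[K+].[K+]
Why: Proposed new method: hydroxide opens the 2-pyrone to the (2E)-3-methoxy-5,7-dioxo-2-enoate 8, whose fixed enol-ether carbon C-2 (cis to the chain) adds to the C-7 ketone in a six-membered aldol closure as in alkylresorcylic-acid biosynthesis, and dehydration aromatises to carboxylate 9 (closest known reaction: the aqueous-KOH conversion of 6-(2-oxoalkyl)-4-hydroxy-2-pyrones into 6-alkyl-β-resorcylic acids, where the carboxylate blocks the competing Claisen mode); the enolised 5,7-diketone shields the β-hydroxy ketone from retro-aldol and dehydration, and 9, never acidified so that it cannot lactonise to the dihydroisocoumarin, is then attacked by Fremy's radical at the carbon para to the phenol, which bears the carboxylate, so that loss of CO2 gives the p-quinone directly (closest known reaction: Teuber oxidation with loss of a para substituent and oxidative decarboxylation of 4-hydroxybenzoic acids to p-benzoquinones); the stereocentre is untouched.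

Step 5
Reactants: 10 2-[(2R)-2-hydroxypentadecyl]-6-methoxy-1,4-benzoquinone
Product: 12 3-[(2R)-2-acetoxypentadecyl]-5-methoxybenzene-1,2,4-triyl triacetate, via quinone acetate 11 (not isolated)
Conditions: Ac2O, H2SO4 (cat.), 0 °C → rt
Reagents that add atoms: acetic anhydride, CC(=O)OC(C)=O
Why: Thiele–Winter acetoxylation, in which the side-chain hydroxyl is acetylated first with retention (O–H cleavage, which also stops it adding to the quinone) and acetate then adds para to the methoxy group, β to the carbonyl not deactivated by the vinylogous-ester oxygen and hence next to the side chain, followed by enolisation and O-acetylation.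

Step 6
Reactants: 12 3-[(2R)-2-acetoxypentadecyl]-5-methoxybenzene-1,2,4-triyl triacetate
Product: 14 (2R)-1-(2-hydroxy-5-methoxy-3,6-dioxocyclohexa-1,4-dien-1-yl)pentadecan-2-yl acetate (target CNP0332196.1), via benzenetriol acetate 13 (not isolated)
Conditions: K2CO3 (3.5 equiv), MeOH, 0 °C, Ar; then air, 0 °C → rt; 1 M HCl
Reagents that add atoms: none
Why: base-mediated transesterification cleaves the three aryl acetates far faster than the hindered secondary alkyl acetate, and the resulting 1,2,4-benzenetriol 13 autoxidises in air to the 2-hydroxy-1,4-benzoquinone; the stereocentre is not involved.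

## Compound list

1 | tetradecanoyl chloride | CCCCCCCCCCCCCC(=O)Cl | starting material
2 | Meldrum's acid (2,2-dimethyl-1,3-dioxane-4,6-dione) | CC1(C)OC(=O)CC(=O)O1 | starting material
3 | 5-(1-hydroxytetradecylidene)-2,2-dimethyl-1,3-dioxane-4,6-dione | CCCCCCCCCCCCCC(O)=C1C(=O)OC(C)(C)OC1=O | intermediate
4 | methyl 3-oxohexadecanoate | CCCCCCCCCCCCCC(=O)CC(=O)OC | intermediate
5 | methyl (3R)-3-hydroxyhexadecanoate | CCCCCCCCCCCCC[C@H](CC(=O)OC)O | intermediate
6 | 4-methoxy-6-methyl-2H-pyran-2-one | CC1=CC(OC)=CC(=O)O1 | starting material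
7 | 6-[(4R)-4-hydroxy-2-oxoheptadecyl]-4-methoxy-2H-pyran-2-one | CCCCCCCCCCCCC[C@H](CC(=O)CC1=CC(OC)=CC(=O)O1)O | intermediate
8 | (2E,9R)-9-hydroxy-3-methoxy-5,7-dioxodocos-2-enoic acid | CCCCCCCCCCCCC[C@H](CC(=O)CC(=O)C/C(OC)=C\C(=O)O)O | intermediate
9 | 4-hydroxy-6-[(2R)-2-hydroxypentadecyl]-2-methoxybenzoic acid | CCCCCCCCCCCCC[C@H](Cc1cc(O)cc(OC)c1C(=O)O)O | intermediate
10 | 2-[(2R)-2-hydroxypentadecyl]-6-methoxy-1,4-benzoquinone | CCCCCCCCCCCCC[C@H](CC1=CC(=O)C=C(OC)C1=O)O | intermediate
11 | (2R)-1-(5-methoxy-3,6-dioxocyclohexa-1,4-dien-1-yl)pentadecan-2-yl acetate | CCCCCCCCCCCCC[C@H](CC1=CC(=O)C=C(OC)C1=O)OC(C)=O | intermediate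
12 | 3-[(2R)-2-acetoxypentadecyl]-5-methoxybenzene-1,2,4-triyl triacetate | CCCCCCCCCCCCC[C@H](Cc1c(OC(C)=O)c(OC(C)=O)cc(OC)c1OC(C)=O)OC(C)=O | intermediate
13 | (2R)-1-(2,3,6-trihydroxy-5-methoxyphenyl)pentadecan-2-yl acetate | CCCCCCCCCCCCC[C@H](Cc1c(O)c(O)cc(OC)c1O)OC(C)=O | intermediate
14 | (2R)-1-(2-hydroxy-5-methoxy-3,6-dioxocyclohexa-1,4-dien-1-yl)pentadecan-2-yl acetate | CCCCCCCCCCCCC[C@H](CC1=C(O)C(=O)C=C(OC)C1=O)OC(C)=O | target

## Step count and risk

Total steps: 6. Longest linear sequence: 6 steps (1 → 14).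

**Step 4 (highest risk).** Hydroxide may cleave the enol-ether methyl before the aldol closes, and Fremy's radical may attack ortho instead of ipso at the hindered carboxylate carbon. The fallback sets out from 5 and returns at 10. It uses the free-hydroxyl pyrone series, for which the aqueous-KOH aldol mode is established, and replaces ipso-decarboxylation by protodecarboxylation and C–H oxidation. The dianion of 4-hydroxy-6-methyl-2H-pyran-2-one (triacetic acid lactone; LiN(i-Pr)2, THF, −78 → 0 °C) is acylated by 5 to give 4-hydroxy-6-[(4R)-4-hydroxy-2-oxoheptadecyl]-2H-pyran-2-one F1. Treatment with 2 M aq KOH converts it into 2,4-dihydroxy-6-[(2R)-2-hydroxypentadecyl]benzoic acid F2, which is not isolated but buffered to pH 5–6 and warmed to 90 °C to lose CO2 and give 5-[(2R)-2-hydroxypentadecyl]benzene-1,3-diol F3. Teuber oxidation (ON(SO3K)2, KH2PO4, H2O/acetone) para to one hydroxyl gives 2-hydroxy-6-[(2R)-2-hydroxypentadecyl]-1,4-benzoquinone F4, and its vinylogous-acid hydroxyl alone is methylated by TMSCHN2 (MeOH/toluene, 0 °C) to give 10.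

**Step 3.** The ester carries a lithium alkoxide, which lowers its electrophilicity, and the vinylogous enolate is only a modest nucleophile. The fallback sets out from 5 and returns at 7. It masks the hydroxyl and changes the acyl donor to a Weinreb amide. TBSCl/imidazole (DMF) gives methyl (3R)-3-[(tert-butyldimethylsilyl)oxy]hexadecanoate F5. MeNHOMe·HCl/i-PrMgCl (THF, −20 °C) gives (3R)-3-[(tert-butyldimethylsilyl)oxy]-N-methoxy-N-methylhexadecanamide F6. Lithiated 6 (2.2 equiv, THF, −78 °C) adds once to give 6-[(4R)-4-[(tert-butyldimethylsilyl)oxy]-2-oxoheptadecyl]-4-methoxy-2H-pyran-2-one F7, and aqueous HF in MeCN (0 °C) removes the silyl group without β-elimination to give 7.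

**Step 5.** The free side-chain hydroxyl may add to the quinone before it is acetylated, or acetate may enter next to the methoxy group. The fallback sets out from 10 and returns at 14 directly, so it also bypasses step 6. The alcohol is acetylated on its own (Ac2O, pyridine, CH2Cl2, 0 °C) and 11 is isolated. Nucleophilic epoxidation (30% H2O2, Na2CO3, THF/H2O, 0 °C) of the electron-poor, non-methoxylated double bond gives (2R)-1-(3-methoxy-2,5-dioxo-7-oxabicyclo[4.1.0]hept-3-en-1-yl)pentadecan-2-yl acetate F8 as two epoxide diastereomers that converge. H2SO4 on silica gel (CH2Cl2, rt) opens the epoxide and enolisation of the ketol gives hydroxyquinone 14 (epoxyquinone → hydroxyquinone rearrangement).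

## Further compounds

F1 | step 4 | 4-hydroxy-6-[(4R)-4-hydroxy-2-oxoheptadecyl]-2H-pyran-2-one | CCCCCCCCCCCCC[C@H](CC(=O)CC1=CC(O)=CC(=O)O1)O
F2 | step 4 | 2,4-dihydroxy-6-[(2R)-2-hydroxypentadecyl]benzoic acid | CCCCCCCCCCCCC[C@H](Cc1cc(O)cc(O)c1C(=O)O)O
F3 | step 4 | 5-[(2R)-2-hydroxypentadecyl]benzene-1,3-diol | CCCCCCCCCCCCC[C@H](Cc1cc(O)cc(O)c1)O
F4 | step 4 | 2-hydroxy-6-[(2R)-2-hydroxypentadecyl]-1,4-benzoquinone | CCCCCCCCCCCCC[C@H](CC1=CC(=O)C=C(O)C1=O)O
F5 | step 3 | methyl (3R)-3-[(tert-butyldimethylsilyl)oxy]hexadecanoate | CCCCCCCCCCCCC[C@H](CC(=O)OC)O[Si](C)(C)C(C)(C)C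
F6 | step 3 | (3R)-3-[(tert-butyldimethylsilyl)oxy]-N-methoxy-N-methylhexadecanamide | CCCCCCCCCCCCC[C@H](CC(=O)N(C)OC)O[Si](C)(C)C(C)(C)C
F7 | step 3 | 6-[(4R)-4-[(tert-butyldimethylsilyl)oxy]-2-oxoheptadecyl]-4-methoxy-2H-pyran-2-one | CCCCCCCCCCCCC[C@H](CC(=O)CC1=CC(OC)=CC(=O)O1)O[Si](C)(C)C(C)(C)C
F8 | step 5 | (2R)-1-(3-methoxy-2,5-dioxo-7-oxabicyclo[4.1.0]hept-3-en-1-yl)pentadecan-2-yl acetate (both epoxide diastereomers) | CCCCCCCCCCCCC[C@H](CC12OC1C(=O)C=C(OC)C2=O)OC(C)=O
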